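**Wrong clock.** The pitfall is to treat G as pseudo-first-order, with one time constant. In the eta run D is charged equal to G and falls with it, so the rate follows the square of what is left: G drops from 15.5% to 5.0% between 1.00 h and 3.00 h, then needs until 8.00 h to reach 2.3%.

| flask | G | D | Z | J | remark | time |
|---|---|---|---|---|---|---|
| eta | 2.4 M | 1 equiv | 0.085 M | 0.085 M | run made earlier |  |
| beta | 1.7 M | 1 equiv | 0.085 M | 0.17 M | run made earlier |  |
| flask | 1.7 M | 1.00 equiv | 0.0850 M | 0.0850 M |  | 8.0 h |

| run | time / h | E / % | G / % |
|---|---|---|---|
| eta | 1.00 | 81.6 | 15.5 |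
| eta | 3.00 | 90.7 | 5.0 |
| eta | 5.00 | 92.2 | 3.3 |
| eta | 8.00 | 93.1 | 2.3 |
| beta | 2.00 | 82.2 | 14.1 |
| beta | 4.00 | 86.2 | 8.8 |
| beta | 6.00 | 87.3 | 6.8 |
| beta | 8.00 | 86.8 | 5.7 |

(standard deviation of a reading: 0.5 percentage points)

- average number of monomer units in a chain (unreacted monomers counted as chains of one) at 8.0 h
- part of the G that has reacted at 8.0 h

- each monomer carries two end groups and Z one, which caps an end: a chain counts once for every two ends that are left, dead ends included; the units are half of the end groups of the two monomers charged
- on the list of suspects stand: G + Z -> Q; D + J -> X; E -> L; G + D -> E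
- a link that another step uses up counts as cut, two dead ends; so do two ends of one kind that react with each other

**First rung.** Capping runs beside the early linking: at 1.00 h eta's G and E together already lack 2.90%, against a Z charge of 3.54% of G. In the flask Z is z = 5.00% of G. In the flask J is charged equal to Z, so I assume D ends up losing what G loses and take the two as equal.

**Middle rung.** Let g be G as a share of its charge and y its reciprocal, which rises straight in time for equal partners. I replace the curve by its mean slope between eta's outer readings, 5.29 h⁻¹. Started after capping, that line gives 15.8% at 1.00 h against the reading 15.5%, a small error. Scaled by the G charge, the flask's hourly rise of y, my clock rate, is 3.75 h⁻¹, starting from 1.05.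

**Slow rung.** At 8.00 h eta lacks a further 1.06%, less than its Z share. I read this as the link loss by that time, ℓ, and take the same for the flask over the same hours.

**My reckoning.** With G and D equal, the chains per unit are what E does not hold: w = g + z + ℓ, and dp is the reciprocal of w. At 8.0 h my line for the flask gives g = 3.22%, so c is 96.8%; w is 9.28%, so dp is 10.8.

**Forecast.** The forecast gives dp 10.5 (9.3 to 11.7) and c 96.8% (96% to 97.5%), holding that "Z is essentially consumed, and links are also being lost slowly".

**Result.** The flask gives dp 10.9 and c 97.0%, with G at 2.98% against my 3.22%.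

    G + Z → Q (k = 0.00260 M⁻¹ s⁻¹)
    D + J → X (k = 9.20 × 10⁻⁴ M⁻¹ s⁻¹)
    E → L (k = 5.10 × 10⁻⁷ s⁻¹)
    G + D → E (k = 6.50 × 10⁻⁴ M⁻¹ s⁻¹)

**Earlier reading.** I read the same flask at 2.0 h, amounts held. The clock rate gives g = 11.7%, so c is 88.3%. The link loss, scaled by time, is 0.265%, so w is 17.0% and dp is 5.88. The neighbour flask holds G at 11% and E at 84.0%, with c at 89.2% and dp at 6.24.

(All runs were computed for substances that don't exist; noise was put on by code.)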